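**Assumption:** cembrane numbering is used throughout (C1=C15 is the dihydrofuran alkene, C2 the O-bearing CH, C7/C8 the epoxide, C16 the ring OCH2, C17 the CH2OAc carbon); the target is the (2S,7S,8S,3E,11E) isomer encoded in the SMILES.

**Retrosynthetic overview**
1. Dihydrofuran last: the C2–O–C16 bond by zerovalent-palladium allylic etherification of a macrocyclic 2-hydroxy bis(acetoxymethyl)alkylidene.
2. 14-membered carbocycle: the C1–C2 bond by electrochemical Ni/Cr alkenylation of an enal with a tetrasubstituted alkenyl bromide; C2 is set here under control of the epoxide.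
3. C14–C1 by B-alkyl Suzuki coupling with Br2C=C(CH2OAc)2, after allylic oxidation and methylenation of the prenyl terminus.
4. C4–C5 by electrochemical decarboxylative alkenylation of an epoxy acid with an (E)-3-iodobut-2-enyl silyl ether.
5. (7S,8S)-Epoxide from D-glutamic acid 5-methyl ester (chloride with retention, Cornforth addition, closure with inversion). Ring order: epoxide, carbocycle, dihydrofuran.

**Route**

Step 1
Reactants: 1 D-glutamic acid 5-methyl ester
Product: 2 (2R)-2-chloro-5-methoxy-5-oxopentanoic acid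
Conditions: NaNO2, 6 M HCl, 0 °C to rt
Reagents that add atoms: hydrochloric acid, Cl
Why: Diazotisation of the α-amino acid in hydrochloric acid (chlorodeamination) replaces NH2 by Cl with net retention through double inversion via the α-lactone, so C7 keeps the purchased R configuration.

Step 2
Reactants: 2 (2R)-2-chloro-5-methoxy-5-oxopentanoic acid
Product: 4 methyl (4R)-4-chloro-5-oxohexanoate, via acid chloride 3 (not isolated)
Conditions: (COCl)2, DMF (cat.), CH2Cl2, 0 °C to rt; then MeMgBr (1.0 equiv), Fe(acac)3 (3 mol %), THF, −78 °C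
Reagents that add atoms: methylmagnesium bromide, C[Mg]Br
Why: Acid chloride formation followed by iron-catalysed Grignard acylation stops at the methyl ketone, outpaces attack on the methyl ester at −78 °C and leaves the C–Cl stereocentre untouched.

Step 3
Reactants: 4 methyl (4R)-4-chloro-5-oxohexanoate; 5 5-bromo-2-methylpent-2-ene
Product: 8 (4S,5S)-4,5-epoxy-5,9-dimethyldec-8-enoic acid, via homoprenylmagnesium bromide 6 (not isolated), via bromomagnesium chlorohydrin alkoxide 7 (not isolated)
Conditions: Mg, THF (5 to 6); add 4, THF, −78 °C; then LiOH, H2O/MeOH, 0 °C to rt; dilute H3PO4 to pH 5, 0 °C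
Reagents that add atoms: lithium hydroxide, [Li+].[OH-]
Why: Cornforth addition: with C–Cl held anti to C=O the Grignard reagent enters past H, so the purchased C7 centre sets C8 (S); the alkoxide then displaces chloride with inversion at C7 to give the trans (7S,8S)-epoxide (Cornforth epoxide synthesis), and hydroxide saponifies the remote ester.

Step 4
Reactants: 9 (2E)-3-iodobut-2-en-1-ol
Product: 10 triethyl{[(2E)-3-iodobut-2-en-1-yl]oxy}silane
Conditions: Et3SiCl, imidazole, CH2Cl2, 0 °C
Reagents that add atoms: chlorotriethylsilane, CC[Si](Cl)(CC)CC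
Why: Standard silylation of a primary allylic alcohol keeps C2 at the alcohol level until step 10; no stereocentre is involved and the E-iodoalkene is untouched.

Step 5
Reactants: 8 (4S,5S)-4,5-epoxy-5,9-dimethyldec-8-enoic acid; 10 triethyl{[(2E)-3-iodobut-2-en-1-yl]oxy}silane
Product: 12 triethyl{[(2E,6S,7S)-6,7-epoxy-3,7,11-trimethyldodeca-2,10-dien-1-yl]oxy}silane, via N-hydroxyphthalimide ester 11 (not isolated)
Conditions: N-hydroxyphthalimide, DIC, DMAP (cat.), CH2Cl2, 0 °C; then 10 (1.5 equiv), NiCl2·6H2O (10 mol %), 2,2'-bipyridine (10 mol %), AgNO3 (30 mol %), LiCl, DMF, Mg anode, RVC cathode, constant current, rt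
Reagents that add atoms: none
Why: Nickel-electrocatalytic decarboxylative alkenylation of a redox-active ester: cathodic reduction releases CO2 and the primary C5 radical (two carbons from the epoxide, so no ring opening), which nickel couples with the alkenyl iodide with retention of E geometry; no stereocentre is formed.

Step 6
Reactants: 12 triethyl{[(2E,6S,7S)-6,7-epoxy-3,7,11-trimethyldodeca-2,10-dien-1-yl]oxy}silane
Product: 14 (2E,6S,7S,10E)-6,7-epoxy-2,6,10-trimethyl-12-(triethylsilyloxy)dodeca-2,10-dienal, via allylic alcohol 13 (not isolated)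
Conditions: SeO2 (0.3 equiv), t-BuOOH (3 equiv), CH2Cl2, 0 °C to rt; then MnO2, CH2Cl2, rt
Reagents that add atoms: tert-butyl hydroperoxide, CC(C)(C)OO
Why: Riley allylic oxidation attacks the E-methyl of the terminal isopropylidene group (the other trisubstituted alkene is deactivated by its allylic silyloxy group), and MnO2 takes the allylic alcohol on to the E-enal without touching the epoxide.

Step 7
Reactants: 14 (2E,6S,7S,10E)-6,7-epoxy-2,6,10-trimethyl-12-(triethylsilyloxy)dodeca-2,10-dienal
Product: 15 triethyl{[(2E,6S,7S,10E)-6,7-epoxy-3,7,11-trimethyltrideca-2,10,12-trien-1-yl]oxy}silane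
Conditions: Ph3PCH3Br, KN(SiMe3)2, THF, −78 to 0 °C
Reagents that add atoms: methyltriphenylphosphonium bromide, C[P+](c1ccccc1)(c1ccccc1)c1ccccc1.[Br-]
Why: Wittig methylenation of the enal gives the terminal 1,3-diene; the ylide leaves the epoxide, the silyl ether and the alkene geometries alone.

Step 8
Reactants: 16 2-oxopropane-1,3-diyl diacetate
Product: 17 2-(dibromomethylidene)propane-1,3-diyl diacetate
Conditions: CBr4, PPh3, toluene, 80 °C
Reagents that add atoms: carbon tetrabromide, BrC(Br)(Br)Br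
Why: Ramirez dibromo-olefination of the activated α,α'-diacyloxy ketone; the two bromines are equivalent, so no alkene geometry issue arises later.

Step 9
Reactants: 15 triethyl{[(2E,6S,7S,10E)-6,7-epoxy-3,7,11-trimethyltrideca-2,10,12-trien-1-yl]oxy}silane; 17 2-(dibromomethylidene)propane-1,3-diyl diacetate
Product: 19 2-[(4E,8S,9S,12E)-1-bromo-8,9-epoxy-4,8,12-trimethyl-14-(triethylsilyloxy)tetradeca-4,12-dien-1-ylidene]propane-1,3-diyl diacetate, via alkyl-9-BBN 18 (not isolated)
Conditions: 9-BBN, THF, 0 °C to rt; then 17, Pd(dppf)Cl2 (5 mol %), AsPh3, K3PO4 (aq), DMF, rt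
Reagents that add atoms: none
Why: 9-BBN adds only to the monosubstituted terminus of the diene, and the B-alkyl Suzuki–Miyaura coupling stops after one bromine because the remaining C–Br bond then sits on a tetrasubstituted alkene; either bromine gives the same product.

Step 10
Reactants: 19 2-[(4E,8S,9S,12E)-1-bromo-8,9-epoxy-4,8,12-trimethyl-14-(triethylsilyloxy)tetradeca-4,12-dien-1-ylidene]propane-1,3-diyl diacetate
Product: 20 2-[(4E,8S,9S,12E)-1-bromo-8,9-epoxy-4,8,12-trimethyl-14-oxotetradeca-4,12-dien-1-ylidene]propane-1,3-diyl diacetate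
Conditions: (COCl)2, DMSO, CH2Cl2, −78 to −30 °C; then Et3N
Reagents that add atoms: none
Why: Swern conditions cleave a primary triethylsilyl ether and oxidise it in one operation to the E-enal; acetates, epoxide and alkenyl bromide are inert at low temperature.

Step 11
Reactants: 20 2-[(4E,8S,9S,12E)-1-bromo-8,9-epoxy-4,8,12-trimethyl-14-oxotetradeca-4,12-dien-1-ylidene]propane-1,3-diyl diacetate
Product: 21 2-[(2S,3E,7S,8S,11E)-7,8-epoxy-2-hydroxy-4,8,12-trimethylcyclotetradeca-3,11-dien-1-ylidene]propane-1,3-diyl diacetate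
Conditions: CrCl2 (20 mol %), NiCl2·glyme (5 mol %), Cp2ZrCl2 (1.5 equiv), LiCl, DMF, 2 mM (slow addition), Al anode, nickel-foam cathode, constant current, rt
Reagents that add atoms: none
Why: Proposed new method: an electroreductive Ni/Cr Nozaki–Hiyama–Kishi coupling is run intramolecularly on a tetrasubstituted alkenyl bromide to close the 14-membered ring, in which zerovalent nickel inserts into C–Br, transmetalation to chromium gives an alkenylchromium that adds 1,2 to the tethered enal, Cp2ZrCl2 frees the chromium alkoxide and the cathode returns trivalent to divalent chromium, the C2 centre being set in the macrocyclic transition state under control of the (7S,8S)-epoxide with the 2S alcohol expected but not assured; the closest known chemistry is the intermolecular electrochemical NHK coupling of alkenyl bromides and the stoichiometric NHK macrocyclisations of cembranoid synthesis.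

Step 12
Reactants: 21 2-[(2S,3E,7S,8S,11E)-7,8-epoxy-2-hydroxy-4,8,12-trimethylcyclotetradeca-3,11-dien-1-ylidene]propane-1,3-diyl diacetate
Product: 22 CNP0140293.1
Conditions: Pd(PPh3)4 (5 mol %), Et3N, THF, rt
Reagents that add atoms: none
Why: Tsuji–Trost allylic etherification: zerovalent palladium ionises an allylic acetate and the C2 hydroxyl closes the five-membered ring on the CH2 terminus cis to it (the strained vinyl-epoxide alternative re-opens); the C2–O bond is never broken, so 2S is retained, and the second acetate remains as C17–OAc.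

**Compound list**
1 | D-glutamic acid 5-methyl ester, (2R)-2-amino-5-methoxy-5-oxopentanoic acid | N[C@H](CCC(=O)OC)C(=O)O | starting material
2 | (2R)-2-chloro-5-methoxy-5-oxopentanoic acid | Cl[C@H](CCC(=O)OC)C(=O)O | intermediate
3 | methyl (4R)-4,5-dichloro-5-oxopentanoate | Cl[C@H](CCC(=O)OC)C(Cl)=O | intermediate
4 | methyl (4R)-4-chloro-5-oxohexanoate | Cl[C@H](CCC(=O)OC)C(C)=O | intermediate
5 | 5-bromo-2-methylpent-2-ene | CC(C)=CCCBr | starting material
6 | (4-methylpent-3-en-1-yl)magnesium bromide | CC(C)=CCC[Mg]Br | intermediate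
7 | bromomagnesium alkoxide of methyl (4R,5S)-4-chloro-5-hydroxy-5,9-dimethyldec-8-enoate | CC(C)=CCC[C@](C)(O[Mg]Br)[C@H](Cl)CCC(=O)OC | intermediate
8 | (4S,5S)-4,5-epoxy-5,9-dimethyldec-8-enoic acid | CC(C)=CCC[C@]1(C)O[C@H]1CCC(=O)O | intermediate
9 | (2E)-3-iodobut-2-en-1-ol | I/C(C)=C/CO | starting material
10 | triethyl{[(2E)-3-iodobut-2-en-1-yl]oxy}silane | I/C(C)=C/CO[Si](CC)(CC)CC | intermediate
11 | 1,3-dioxoisoindolin-2-yl (4S,5S)-4,5-epoxy-5,9-dimethyldec-8-enoate | CC(C)=CCC[C@]1(C)O[C@H]1CCC(=O)ON2C(=O)c3ccccc3C2=O | intermediate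
12 | triethyl{[(2E,6S,7S)-6,7-epoxy-3,7,11-trimethyldodeca-2,10-dien-1-yl]oxy}silane | CC(C)=CCC[C@]1(C)O[C@H]1CC/C(C)=C/CO[Si](CC)(CC)CC | intermediate
13 | (2E,6S,7S,10E)-6,7-epoxy-2,6,10-trimethyl-12-(triethylsilyloxy)dodeca-2,10-dien-1-ol | OC/C(C)=C/CC[C@]1(C)O[C@H]1CC/C(C)=C/CO[Si](CC)(CC)CC | intermediate
14 | (2E,6S,7S,10E)-6,7-epoxy-2,6,10-trimethyl-12-(triethylsilyloxy)dodeca-2,10-dienal | O=C/C(C)=C/CC[C@]1(C)O[C@H]1CC/C(C)=C/CO[Si](CC)(CC)CC | intermediate
15 | triethyl{[(2E,6S,7S,10E)-6,7-epoxy-3,7,11-trimethyltrideca-2,10,12-trien-1-yl]oxy}silane | C=C/C(C)=C/CC[C@]1(C)O[C@H]1CC/C(C)=C/CO[Si](CC)(CC)CC | intermediate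
16 | 2-oxopropane-1,3-diyl diacetate | CC(=O)OCC(=O)COC(C)=O | starting material
17 | 2-(dibromomethylidene)propane-1,3-diyl diacetate | CC(=O)OCC(COC(C)=O)=C(Br)Br | intermediate
18 | 9-[(3E,7S,8S,11E)-7,8-epoxy-3,7,11-trimethyl-13-(triethylsilyloxy)trideca-3,11-dien-1-yl]-9-borabicyclo[3.3.1]nonane | B1(CC/C(C)=C/CC[C@]2(C)O[C@H]2CC/C(C)=C/CO[Si](CC)(CC)CC)C3CCCC1CCC3 | intermediate
19 | 2-[(4E,8S,9S,12E)-1-bromo-8,9-epoxy-4,8,12-trimethyl-14-(triethylsilyloxy)tetradeca-4,12-dien-1-ylidene]propane-1,3-diyl diacetate | CC(=O)OCC(COC(C)=O)=C(Br)CC/C(C)=C/CC[C@]1(C)O[C@H]1CC/C(C)=C/CO[Si](CC)(CC)CC | intermediate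
20 | 2-[(4E,8S,9S,12E)-1-bromo-8,9-epoxy-4,8,12-trimethyl-14-oxotetradeca-4,12-dien-1-ylidene]propane-1,3-diyl diacetate | CC(=O)OCC(COC(C)=O)=C(Br)CC/C(C)=C/CC[C@]1(C)O[C@H]1CC/C(C)=C/C=O | intermediate
21 | 2-[(2S,3E,7S,8S,11E)-7,8-epoxy-2-hydroxy-4,8,12-trimethylcyclotetradeca-3,11-dien-1-ylidene]propane-1,3-diyl diacetate | CC(=O)OCC(COC(C)=O)=C1CC/C(C)=C/CC[C@]2(C)O[C@H]2CC/C(C)=C/[C@@H]1O | intermediate
22 | CNP0140293.1, (2S,3E,7S,8S,11E)-2,16:7,8-diepoxycembra-1(15),3,11-trien-17-yl acetate | CC(=O)OCC1=C2CC/C(C)=C/CC[C@]3(C)O[C@H]3CC/C(C)=C/[C@@H]2OC1 | target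

**Step count**
Total: 12 steps. Longest linear sequence: 10 steps (steps 1, 2, 3, 5, 6, 7, 9, 10, 11, 12).

**Steps most likely to fail, with fallbacks**

Step 11 (the new macrocyclisation). Risks: slow insertion into the hindered alkenyl bromide, nickel attack on the allylic acetates, Lewis-acid damage to the epoxide, and a poor or reversed ratio at C2. The fallback sets out from 20 and returns at 21, and it sets C2 by hydride delivery to a ring ketone instead of by the C–C bond formation. 20 is cyclised by the classical stoichiometric NHK reaction (CrCl2 in excess, NiCl2 cat., DMSO, 1 mM), which gives 21 together with its C2 epimer 2-[(2R,3E,7S,8S,11E)-7,8-epoxy-2-hydroxy-4,8,12-trimethylcyclotetradeca-3,11-dien-1-ylidene]propane-1,3-diyl diacetate F5. The mixture is oxidised with MnO2 to the cross-conjugated macrocyclic ketone 2-[(3E,7S,8S,11E)-7,8-epoxy-4,8,12-trimethyl-2-oxocyclotetradeca-3,11-dien-1-ylidene]propane-1,3-diyl diacetate F6. Luche reduction (NaBH4, CeCl3·7H2O, MeOH, −78 °C) then delivers hydride from the ring periphery to give 21. The same detour corrects the main route if step 11 favours the 2R alcohol.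

Step 5 (electrochemical decarboxylative alkenylation). Risks: the γ,δ-epoxy acid 8 can lactonise before activation, and the epoxide may not survive the cathode. The fallback sets out from 8 and returns at 12, keeping the carboxyl carbon as C4 instead of excising it. 8 is treated with MeLi (2.2 equiv, Et2O, −78 to 0 °C) to give the methyl ketone (5S,6S)-5,6-epoxy-6,10-dimethylundec-9-en-2-one F1. Horner–Wadsworth–Emmons olefination (triethyl phosphonoacetate, NaH, THF) gives ethyl (2E,6S,7S)-6,7-epoxy-3,7,11-trimethyldodeca-2,10-dienoate F2, the minor 2Z isomer being removed by chromatography. Reduction with i-Bu2AlH (−78 °C) gives (2E,6S,7S)-6,7-epoxy-3,7,11-trimethyldodeca-2,10-dien-1-ol F3, and silylation as in step 4 gives 12.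

Step 9 (hydroboration and mono-Suzuki coupling). Risks: aqueous base with two allylic acetates, palladium ionisation of the allylic acetates of 17, and over-coupling. The fallback sets out from 15 and returns at 19, replacing the aqueous boron coupling by an anhydrous zinc coupling through an isolated iodide. 15 is hydroborated with 9-BBN and the borane is iodinated (I2, NaOMe) to triethyl{[(2E,6S,7S,10E)-6,7-epoxy-13-iodo-3,7,11-trimethyltrideca-2,10-dien-1-yl]oxy}silane F4. Zinc insertion (Zn, LiCl, THF) and a Negishi mono-coupling with 17 (Pd(PPh3)4, THF, rt) then give 19.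

**Further compounds**
F1 | step 5 | (5S,6S)-5,6-epoxy-6,10-dimethylundec-9-en-2-one | CC(C)=CCC[C@]1(C)O[C@H]1CCC(C)=O
F2 | step 5 | ethyl (2E,6S,7S)-6,7-epoxy-3,7,11-trimethyldodeca-2,10-dienoate | CC(C)=CCC[C@]1(C)O[C@H]1CC/C(C)=C/C(=O)OCC
F3 | step 5 | (2E,6S,7S)-6,7-epoxy-3,7,11-trimethyldodeca-2,10-dien-1-ol | CC(C)=CCC[C@]1(C)O[C@H]1CC/C(C)=C/CO
F4 | step 9 | triethyl{[(2E,6S,7S,10E)-6,7-epoxy-13-iodo-3,7,11-trimethyltrideca-2,10-dien-1-yl]oxy}silane | ICC/C(C)=C/CC[C@]1(C)O[C@H]1CC/C(C)=C/CO[Si](CC)(CC)CC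
F5 | step 11 | 2-[(2R,3E,7S,8S,11E)-7,8-epoxy-2-hydroxy-4,8,12-trimethylcyclotetradeca-3,11-dien-1-ylidene]propane-1,3-diyl diacetate | CC(=O)OCC(COC(C)=O)=C1CC/C(C)=C/CC[C@]2(C)O[C@H]2CC/C(C)=C/[C@H]1O
F6 | step 11 | 2-[(3E,7S,8S,11E)-7,8-epoxy-4,8,12-trimethyl-2-oxocyclotetradeca-3,11-dien-1-ylidene]propane-1,3-diyl diacetate | CC(=O)OCC(COC(C)=O)=C1CC/C(C)=C/CC[C@]2(C)O[C@H]2CC/C(C)=C/C1=O
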